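| flask | substrate | first nucleophile | gas | remark | time |
|---|---|---|---|---|---|
| west | 2 M | 1.05 equiv | 200 mM (held) | the very flask that is asked about, followed so far |  |
| north | 2 M | 0.70 equiv | 200 mM (held) | run made earlier |  |
| flask | 2.0 M | 1.05 equiv | 200 mM (held) |  | 15 h |

| run | time / h | target / % | substrate / % |
|---|---|---|---|
| west | 0.333 | 0.5 | 99.0 |
| west | 0.833 | 2.4 | 97.2 |
| west | 2.00 | 4.2 | 93.3 |
| west | 5.00 | 9.1 | 83.5 |
| north | 1.33 | 2.9 | 95.3 |
| north | 3.00 | 4.5 | 90.7 |
| north | 6.00 | 8.3 | 80.5 |
| north | 15.0 | 16.3 | 58.9 |

(scatter of a reading: 0.5 percentage points)

- at the start none of second nucleophile is dissolved
- the numbers in the tables scatter by 0.5 percentage points (one standard deviation)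
- steps that have been proposed: gas <-> second nucleophile; substrate -> intermediate; first nucleophile + intermediate -> target; second nucleophile + intermediate -> other capture product

- how much target there is at 15 h, in percent of the substrate charged
- the change that raises the amount of target at 15 h, in percent of the substrate charged most ("none" if none brings more than 2 percentage points) (ash / larch / elm / none)
- amount of target at 15 h, in percent of the substrate charged, after larch

- ash: doubling the transfer coefficient of the gas, all else as stated
- larch: doubling the saturation concentration of gas, all else as stated
- elm: doubling the amount of first nucleophile, all else as stated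

**Early times.** From early times to their last readings I saw the west and north runs lose substrate at 0.0361 h⁻¹ and 0.0353 h⁻¹, alike though their first nucleophile differed. So I took north's loss by 15.0 h, 41.1% of the charge, for the flask, which is the west run followed further.

**Rival equivalent.** I counted lost substrate as target or other capture product, and took mean first nucleophile as its charge minus half the target formed. North then gave 0.941: the rival equivalent, the fraction of the substrate charge of first nucleophile that takes as much intermediate as the dissolved second nucleophile does, a selectivity factor in charge units. With dissolved second nucleophile held steady, the target share is mean/(mean + rival equivalent).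

**First way.** In the flask, the full charge gave a share of 52.7% and 21.7% target. The mean was therefore 0.942, the share 50.0%, and the target 20.6%. The share at the end was 47.3%, and the mean of the two ends, 50.0%, matched the share at the mean.

**Second way.** West's reading at 5.00 h gave 0.817, hence 22.0% for the flask. The two ways parted by 1.4 percentage points. West's target of 9.1% carried the same scatter as north's, which was nearly twice as large, so I kept 20.6%.

**The changes.** Taking second nucleophile at saturation, larch doubled the rival equivalent and gave 14.0%. Elm gave 27.8%. Ash has no term in the rule.

**The result.** The forecast gave 21% (19.8% to 22.2%), elm as best, and 14% (12.3% to 15.8%) after larch: “Larch doubles the dissolved competitor”. The flask gives 21.4%, 14.8% after larch, and elm as best, with 6.9 points.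

    gas ⇌ second nucleophile, rate k1*(csat - [second nucleophile]) (kL = 4.80 h⁻¹)
    substrate → intermediate (k = 0.0350 h⁻¹)
    first nucleophile + intermediate → target (k = 29.0 L mol⁻¹ h⁻¹)
    second nucleophile + intermediate → other capture product (k = 260 L mol⁻¹ h⁻¹)

**What stood.** In the flask, the half-life of intermediate towards target at 15.0 h, 0.86 min, is far shorter than the 20 h of substrate going to intermediate, and intermediate stands at 0.0208%. The flask's target moves by 5 points with first nucleophile at 0.654 equiv or 1.71 equiv. In a neighbour flask with 0.80 M substrate, the same equivalents and the same time, the rival equivalent becomes 2.35 of that smaller charge, which gives 12.1%. The computed neighbour flask gives 12.8%.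

Readings and results come from a simulation for substances that don't exist.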